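**Charge over rate.** Divide the charge of solid substrate by the rate at which the solution clears it, with gas phase held at 40 mM, and you have an estimate of the time at which control of target changes hands.

| setting | eta | zeta | flask |
|---|---|---|---|
| solid substrate | 0.42 M | 0.66 M | 0.30 M |
| gas phase | 40 mM (held) | 40 mM (held) | 40 mM (held) |
| remark | run made earlier | run made earlier |  |
| time |  |  | 10 min |

- eta (time / min: target / %): 0.167: 4.7; 0.333: 11.2; 0.833: 24.4; 2.00: 11.6; 4.00: 6.9; 10.0: 5.3
- zeta (time / min: target / %): 0.167: 2.8; 0.333: 7.4; 0.833: 16.0; 2.00: 14.4; 4.00: 6.6; 10.0: 5.4

(scatter of a reading: 0.3 percentage points)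

* time up to 10 min at which target stands highest
* the amount of target, in percent of the solid substrate charged, at that time

- solid, in amounts per volume of the solution: solid substrate
- at the start none of the gas phase is in solution
- at the start none of the solid substrate is in solution

**Excess solid.** Take first the extreme where solid is in excess. You then expect target in molar terms to follow one curve, zero order in the charge, and the two runs read alike: at 0.833 min eta reads 0.102 M and zeta 0.106 M.

**Solid absent.** In the other extreme no solid is left, and you expect target to fall, as the eta and zeta readings do late, to 5.3% and 5.4% at 10.0 min.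

**The crossing.** The real flask lies between: you expect it to ride the first curve until its charge is cleared, then fall, so you take the peak as the crossing. Eta's highest reading, at 0.833 min, gives a rough clearing rate, charge over the time of that reading, of 0.504 M min⁻¹. For zeta this means 1.31 min, which lies between its readings at 0.833 min and 2.00 min. For this flask you reckon 0.595 min, and eta's curve, taken straight between 0.333 min and 0.833 min, gives 0.0761 M, or 25.4% of the charge.

The forecast reads “Formation is therefore independent of the charge” and gives 0.62 min (0.45 min to 0.8 min) and 27.5% (24.5% to 31%), both higher than your reckoning.

**The flask.** The flask peaks at 0.647 min with 26.4%, and its solid substrate then stands at 0%. The clearing rate times that time gives 0.326 M, against 0.30 M charged.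

    dissolved gas + target → over-reacted product (k = 0.100 M⁻¹ s⁻¹)
    starting material + dissolved gas ⇌ target (K = 59.0 M⁻¹, k = 1.70 M⁻¹ s⁻¹)
    gas phase ⇌ dissolved gas, rate k3*(csat - [dissolved gas]) (kL = 0.620 s⁻¹)
    starting material ⇌ dormant form (K = 25.0, k = 0.0840 s⁻¹)
    solid substrate ⇌ starting material, rate k5*(cs5 - [starting material]) while solid is left; crystals form when [starting material] > cs5 (solubility = 0.150 M, k = 0.100 s⁻¹)

**Larger charge.** For the neighbouring flask with 1.2 M, the clearing rate gives an estimated clearing time of 2.38 min. That flask's best is 14.3% of its charge, or 0.172 M, twice this flask's 0.0792 M.

The numbers in the tables are calculated with made-up constants; the scatter is artificial.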